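**Assumption (one line):** the SMILES is read literally, i.e. (R) at the carbinol carbon and the exocyclic Br cis to C4 / trans to the ring oxygen, which is (5E) by CIP.

## Retrosynthetic overview

1. Target ⇐ anti 5-exo-dig bromolactonisation of the enynoic acid 16. This closes the only ring last and fixes the exocyclic C=CHBr geometry (O and Br add anti, so Br ends up syn to C4).
2. Acid 16 ⇐ one-carbon alkyne homologation of a β-formyl acrylate (13), released by oxidative opening of 2-silyloxyfuran 12.
3. Furan 12 ⇐ 4-bromobutenolide 11, a temporary ring that places Br at C4 and locks the carboxyl cis to C5; 11 ⇐ bromolactonisation of 2,3-allenoic acid 10 ⇐ Tsuji carbonylation of propargylic carbonate 8.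
4. The carbinol stereocentre ⇐ ketoreductase reduction of ynone 3, made from bis(trimethylsilyl)acetylene and butanoyl chloride.
5. Ring order: temporary butenolide (step 9) → opened (step 11) → final butenolide (step 15).

## Route

**Step 1**
Reactants: 1 bis(trimethylsilyl)acetylene; 2 butanoyl chloride
Product: 3 1-(trimethylsilyl)hex-1-yn-3-one
Conditions: AlCl3, CH2Cl2, 0 °C
Reagents that add atoms: none (both carbon partners are reactants 1 and 2)
Why: Friedel–Crafts-type ipso-acylation of the alkynylsilane by the acylium ion; the resulting ynone is deactivated towards a second acylation.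

**Step 2**
Reactants: 3
Product: 4 (3R)-1-(trimethylsilyl)hex-1-yn-3-ol
Conditions: (R)-selective (anti-Prelog) ketoreductase (NADPH-dependent alcohol dehydrogenase, chosen by panel screen), NADP+ (cat.), i-PrOH, phosphate buffer pH 7, 30 °C
Reagents that add atoms: none (hydride from i-PrOH via NADPH)
Why: Enzymatic asymmetric ketone reduction; with the rigid silylalkynyl arm in the large pocket and propyl in the small one, hydride goes to the si face and gives the (R)-carbinol, the only stereocentre of the target.

**Step 3**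
Reactants: 4
Product: 5 (3R)-3-(tert-butyldimethylsilyloxy)-1-(trimethylsilyl)hex-1-yne
Conditions: TBSCl, imidazole, DMF, rt
Reagents that add atoms: TBSCl, CC(C)(C)[Si](C)(C)Cl
Why: Standard silyl ether formation; the stereocentre is not involved.

**Step 4**
Reactants: 5
Product: 6 (3R)-3-(tert-butyldimethylsilyloxy)hex-1-yne
Conditions: K2CO3, MeOH, rt
Reagents that add atoms: none
Why: Methoxide-mediated protodesilylation removes only the C(sp)–SiMe3 group; the O–TBS ether is stable.

**Step 5**
Reactants: 6
Product: 7 (4R)-4-(tert-butyldimethylsilyloxy)hept-2-yn-1-ol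
Conditions: n-BuLi, THF, −78 °C; (CH2O)n, −78 °C → rt
Reagents that add atoms: paraformaldehyde (formaldehyde), C=O
Why: Lithium acetylide addition to formaldehyde (hydroxymethylation).

**Step 6**
Reactants: 7
Product: 8 (4R)-4-(tert-butyldimethylsilyloxy)hept-2-yn-1-yl methyl carbonate
Conditions: ClCO2Me, pyridine, CH2Cl2, 0 °C
Reagents that add atoms: methyl chloroformate, COC(=O)Cl
Why: O-acylation of the primary alcohol gives the carbonate leaving group needed for Pd(0) ionisation.

**Step 7**
Reactants: 8
Product: 9 methyl 2-[(1R)-1-(tert-butyldimethylsilyloxy)butyl]buta-2,3-dienoate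
Conditions: Pd2(dba)3·CHCl3 (2.5 mol %), PPh3 (10 mol %), CO (10 atm), MeOH, 40 °C
Reagents that add atoms: carbon monoxide, [C-]#[O+]; methanol, CO
Why: Tsuji carbonylation: SN2′ oxidative addition/decarboxylation gives an allenyl-Pd species, CO insertion and methanolysis give the 2-substituted 2,3-dienoate; the silyl ether is not a leaving group.

**Step 8**
Reactants: 9
Product: 10 2-[(1R)-1-(tert-butyldimethylsilyloxy)butyl]buta-2,3-dienoic acid
Conditions: LiOH, THF–H2O, 0 °C → rt; then KHSO4 to pH 3
Reagents that add atoms: lithium hydroxide, [Li+].[OH-]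
Why: Saponification; the α-carbon is fully substituted, so no allene–alkyne isomerisation through an α-anion is possible.

**Step 9**
Reactants: 10
Product: 11 4-bromo-3-[(1R)-1-(tert-butyldimethylsilyloxy)butyl]furan-2(5H)-one
Conditions: NBS, K2CO3, MeCN–H2O, 0 °C → rt
Reagents that add atoms: N-bromosuccinimide, O=C1CCC(=O)N1Br
Why: Electrophilic bromolactonisation of a 2,3-allenoic acid: Br+ adds to the central allene carbon and the carboxylate closes on the CH2 terminus, giving the β-bromobutenolide.

**Step 10**
Reactants: 11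
Product: 12 4-bromo-3-[(1R)-1-(tert-butyldimethylsilyloxy)butyl]-2-(triisopropylsilyloxy)furan
Conditions: TIPSOTf, Et3N, CH2Cl2, 0 °C
Reagents that add atoms: TIPSOTf, CC(C)[Si](C(C)C)(C(C)C)OS(=O)(=O)C(F)(F)F
Why: Soft enolisation at C5 (the only acidic position) gives the aromatic 2-silyloxyfuran.

**Step 11**
Reactants: 12
Product: 13 triisopropylsilyl (2E)-3-bromo-2-[(1R)-1-(tert-butyldimethylsilyloxy)butyl]-4-oxobut-2-enoate (ester and formyl cis)
Conditions: DMDO, acetone–CH2Cl2, −78 → 0 °C
Reagents that add atoms: dimethyldioxirane, CC1(C)OO1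
Why: Oxidative ring-opening of the 2-silyloxyfuran (O-transfer to C5, silyl shift to the carboxylate) gives the silyl 4-oxo-2-enoate; because it comes from a ring, ester and aldehyde are necessarily cis on the tetrasubstituted alkene.

**Step 12**
Reactants: 13
Product: 14 triisopropylsilyl (2E)-3-bromo-2-[(1R)-1-(tert-butyldimethylsilyloxy)butyl]pent-2-en-4-ynoate
Conditions: TMSCHN2, LDA, THF, −78 → 0 °C
Reagents that add atoms: trimethylsilyldiazomethane, C[Si](C)(C)C=[N+]=[N-]
Why: Colvin rearrangement: 1,2-addition to the aldehyde, Peterson-type loss of silanolate and N2, then 1,2-H shift of the alkylidene carbene gives the terminal alkyne; the hindered silyl ester and the alkene geometry are untouched.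

**Step 13**
Reactants: 14
Product: 15 (2E)-3-bromo-2-[(1R)-1-hydroxybutyl]pent-2-en-4-ynoic acid
Conditions: 48% aq. HF, MeCN, 0 °C → rt
Reagents that add atoms: none
Why: Acidic global desilylation cleaves the silyl ester and the TBS ether without any base or nucleophile that could attack the bromo-enyne.

**Step 14**
Reactants: 15
Product: 16 (2E)-2-[(1R)-1-(acetyloxy)butyl]-3-bromopent-2-en-4-ynoic acid (CO2H and ethynyl cis)
Conditions: Ac2O, Sc(OTf)3 (1 mol %), MeCN, −20 °C; then H2O–THF
Reagents that add atoms: acetic anhydride, CC(=O)OC(C)=O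
Why: Lewis-acid-catalysed O-acetylation avoids nucleophilic amines; the transient mixed anhydride at CO2H is hydrolysed on aqueous work-up, and the C–O stereocentre is not broken.

**Step 15**
Reactants: 16
Product: 17 acetoxyfimbrolide, (1R)-1-[(5E)-4-bromo-5-(bromomethylidene)-2-oxo-2,5-dihydrofuran-3-yl]butyl acetate
Conditions: NBS, KHCO3, Bu4NOH (cat.), CH2Cl2–H2O, 0 °C, dark
Reagents that add atoms: N-bromosuccinimide, O=C1CCC(=O)N1Br
Why: Anti 5-exo-dig bromolactonisation of the alkynoic acid: the cis carboxylate attacks the internal alkyne carbon anti to Br+, so the new Br is trans to the ring oxygen and syn to C4 as in the target; formed last and worked up in the dark to avoid E→Z equilibration.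

## Compound list

1 | bis(trimethylsilyl)acetylene | C[Si](C)(C)C#C[Si](C)(C)C | starting material
2 | butanoyl chloride | CCCC(=O)Cl | starting material
3 | 1-(trimethylsilyl)hex-1-yn-3-one | CCCC(=O)C#C[Si](C)(C)C | intermediate
4 | (3R)-1-(trimethylsilyl)hex-1-yn-3-ol | CCC[C@@H](O)C#C[Si](C)(C)C | intermediate
5 | (3R)-3-(TBSO)-1-(trimethylsilyl)hex-1-yne | CCC[C@@H](O[Si](C)(C)C(C)(C)C)C#C[Si](C)(C)C | intermediate
6 | (3R)-3-(TBSO)hex-1-yne | CCC[C@@H](O[Si](C)(C)C(C)(C)C)C#C | intermediate
7 | (4R)-4-(TBSO)hept-2-yn-1-ol | CCC[C@@H](O[Si](C)(C)C(C)(C)C)C#CCO | intermediate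
8 | (4R)-4-(TBSO)hept-2-yn-1-yl methyl carbonate | CCC[C@@H](O[Si](C)(C)C(C)(C)C)C#CCOC(=O)OC | intermediate
9 | methyl 2-[(1R)-1-(TBSO)butyl]buta-2,3-dienoate | CCC[C@@H](O[Si](C)(C)C(C)(C)C)C(=C=C)C(=O)OC | intermediate
10 | 2-[(1R)-1-(TBSO)butyl]buta-2,3-dienoic acid | CCC[C@@H](O[Si](C)(C)C(C)(C)C)C(=C=C)C(=O)O | intermediate
11 | 4-bromo-3-[(1R)-1-(TBSO)butyl]furan-2(5H)-one | CCC[C@@H](O[Si](C)(C)C(C)(C)C)C1=C(Br)COC1=O | intermediate
12 | 4-bromo-3-[(1R)-1-(TBSO)butyl]-2-(TIPSO)furan | CCC[C@@H](O[Si](C)(C)C(C)(C)C)c1c(Br)coc1O[Si](C(C)C)(C(C)C)C(C)C | intermediate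
13 | TIPS (2E)-3-bromo-2-[(1R)-1-(TBSO)butyl]-4-oxobut-2-enoate | CCC[C@@H](O[Si](C)(C)C(C)(C)C)/C(C(=O)O[Si](C(C)C)(C(C)C)C(C)C)=C(Br)/C=O | intermediate
14 | TIPS (2E)-3-bromo-2-[(1R)-1-(TBSO)butyl]pent-2-en-4-ynoate | CCC[C@@H](O[Si](C)(C)C(C)(C)C)/C(C(=O)O[Si](C(C)C)(C(C)C)C(C)C)=C(Br)/C#C | intermediate
15 | (2E)-3-bromo-2-[(1R)-1-hydroxybutyl]pent-2-en-4-ynoic acid | CCC[C@@H](O)/C(C(=O)O)=C(Br)/C#C | intermediate
16 | (2E)-2-[(1R)-1-acetoxybutyl]-3-bromopent-2-en-4-ynoic acid | CCC[C@@H](OC(C)=O)/C(C(=O)O)=C(Br)/C#C | intermediate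
17 | acetoxyfimbrolide | CCC[C@@H](OC(C)=O)C1=C(Br)/C(=C\Br)OC1=O | target

## Step count and risks

Total steps: 15. Longest linear sequence: 15 (fully linear).

Three steps most likely to fail:

1. **Step 15 (anti-bromolactonisation of an electron-poor bromo-enyne; 5-exo vs 6-endo, E-integrity).** Fallback: convert 16 to the 1-bromoalkyne (NBS, cat. AgNO3) and cyclise under Ag(I) to the (5Z)-isomer, then photoisomerise (about 350 nm) to the E/Z mixture, separate the E isomer by HPLC and recycle Z.
2. **Step 12 (Colvin homologation next to a silyl ester and vinyl bromide).** Fallback: two-step alkyne construction by Wittig bromomethylenation of aldehyde 13 (Ph3P+CH2Br Br−, KOt-Bu, −78 °C) to the 1-bromodiene, then dehydrobromination (TBAF or DBU) to the enyne.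
3. **Steps 10–11 (silyloxyfuran formation and oxidation; the furylic OTBS could ionise or eliminate).** Fallback: oxidise C5 by Wohl–Ziegler bromination of 11 (NBS, AIBN) and silver-assisted hydrolysis to the 5-hydroxybutenolide, then homologate its ring-opened aldehyde carboxylate with the Ohira–Bestmann reagent (K2CO3, MeOH) to reach the TBS-protected enynoic acid.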